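Read both flasks at 4.0 min and ask how many minutes of full gas each has had by then, since E starts with none in solution.

all flasks: E 77 mM (held)

| run | L | temperature | remark | time |
|---|---|---|---|---|
| autumn | 0.038 M | 0 °C | run made earlier |  |
| dawn | 0.13 M | 20 °C | run made earlier |  |
| Saturday's | 0.20 M |  | at 35 °C until 50 s, from then on at 5 °C | 4.0 min |
| Friday's | 0.060 M |  | at 5 °C throughout | 4.0 min |

| run | time / min | J / % |
|---|---|---|
| autumn | 2.00 | 4.9 |
| autumn | 6.00 | 20.4 |
| autumn | 12.0 | 40.1 |
| autumn | 15.0 | 47.3 |
| autumn | 25.0 | 62.9 |
| dawn | 0.667 | 3.8 |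
| dawn | 2.00 | 20.0 |
| dawn | 4.00 | 42.7 |
| dawn | 6.00 | 59.4 |
| dawn | 8.00 | 68.9 |

(readings scatter by 0.3 percentage points)

- which one finishes higher in amount of J, in percent of the L charged ("neither" within 2 percentage points) (Saturday's / Friday's / neither)
- amount of J at the end, in percent of the L charged, Saturday's
- amount of J at the end, in percent of the L charged, Friday's

- the analysis behind the earlier runs scatters by 0.3 percentage points, standard deviation
- at the start none of E is in solution

Take the logarithm of the L remaining. The middle readings of the autumn run give a pseudo-first-order constant of 0.0458 min⁻¹, and those of the dawn run give 0.170 min⁻¹. Carry the same factor per degree: that reads 0.0636 min⁻¹ at 5 °C and 0.452 min⁻¹ at 35 °C. Extend the straight autumn line back to the time axis. It cuts at the lag, the minutes a flask loses while E dissolves, 1.02 min, which I take as the same at each temperature. Gas time is then the reading time less the lag multiplied by the fraction of saturation reached.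

Friday's has 3.00 min of gas time. By these readings its L takes dissolved E at 0.0495 min⁻¹, far slower than E dissolves, so the rule stands and gives 17.4%.

In Saturday's hot stage, by these readings, L takes dissolved E at 1.18 min⁻¹, faster than the 0.980 min⁻¹ at which it dissolves. My reckoning therefore puts dissolved E at 37.9% of saturation by 50 s, and the stage earns 0.203 min of gas time. Now bracket the cold stage. On this reckoning, starting it saturated gives a ceiling of 25.4%, and starting it empty gives a floor of 20.6%. Crediting the dissolved share as a correction, I commit to 22.5%, which puts Saturday's ahead of Friday's by more than the margin.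

The forecast names Saturday's, with 18% (14% to 22%) for Friday's and 30% (24% to 36%) for Saturday's, above my ceiling, holding of Saturday's hot stage that “E is already about 70% dissolved”.

The flasks give 23.1% for Saturday's and 18.8% for Friday's, so Saturday's finishes higher.

    E ⇌ X, rate k1*(csat - [X]) (kL = 0.662 min⁻¹)
    L + X ⇌ J (K = 170 M⁻¹, k = 14.7 M⁻¹ min⁻¹, Ea = 61.0 kJ mol⁻¹, ΔH = −7.00 kJ mol⁻¹)
    X + J → D (k = 0.812 M⁻¹ min⁻¹, Ea = 45.0 kJ mol⁻¹)
    X → Z (k = 0.236 min⁻¹, Ea = 95.0 kJ mol⁻¹)
    (constants at 35 °C)

At 0.833 min, Saturday's held 0.0137 M of X, the dissolved gas, which is less than my 0.0292 M, and 10.7% of J, which is more than my 8.77%. Now take Friday's charge at 5 °C and read it at 1.5 min. The lag leaves 0.714 min of gas time, which gives 4.44% of J. That flask holds 4.50% of J.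

(The numbers in the tables are simulated with made-up constants; noise was put on by code.)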